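**Plan**
- Target numbering: ring C1(OBz)–C2=C3–C4(OBz)–C5(OH)(CH2OH)–C6(OH). Cuts, in order: C2=C3 (ring-closing metathesis), C3–C4 (vinyl Grignard on a lactol aldehyde), C5–CH2OH (formaldehyde aldol).
- Enabling feature: the only ring is a cyclohexene whose cis olefin C2=C3 lies between the two O-bearing allylic carbons C1 and C4. Its cis-5,6-diol can carry a temporary cis-fused acetonide that holds both vinyl carbinol arms on one face. Opened at C2=C3, the core is a branched octa-1,7-diene of galacto configuration (meso but for the C5 branch), which is a D-mannose chain.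
- Forward: D-mannose diacetonide is hydroxymethylated at C2, vinylated at C1, silylated and benzoylated, and its 5,6-diol is turned into the second vinyl group. The carbocycle is then closed, and acetonide and silyl ether are removed.
- Stereochemistry: mannose C2, C3, C4 become target C5, C6, C1 (chiral pool; CH2OH enters C2 with retention of the C–O configuration). Target C4 comes from chelation-controlled vinyl addition. Mannose C5 becomes olefinic C2 and mannose C6 leaves as ethene.

Key step: step 7

Remark: the lactol formed in step 1 is expected as an anomeric mixture; one anomer is drawn, and the anomeric centre is consumed in step 2.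

**Step 1**
Reactants: 1 2,3:5,6-di-O-isopropylidene-α-D-mannofuranose; 2 formaldehyde
Product: 3 2-C-(hydroxymethyl)-2,3:5,6-di-O-isopropylidene-D-mannofuranose
Conditions: 37% aq. HCHO (excess), K2CO3, MeOH, reflux
Reagents that add atoms: none
Why: Base-mediated crossed aldol of the ring-opened aldehyde with formaldehyde, in which the C2 enolate (sp2 carbon inside the dioxolane) should take up formaldehyde anti to the C3 side chain, giving the only adduct whose formyl group stays cis to O-4 and can reclose to the cis-fused furanose, so the C2–O configuration of mannose is kept and the quaternary carbinol (target C5) is set.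

**Step 2**
Reactants: 3 2-C-(hydroxymethyl)-2,3:5,6-di-O-isopropylidene-D-mannofuranose; 4 vinylmagnesium bromide (CH2=CHMgBr)
Product: 5 1,2-dideoxy-4-C-(hydroxymethyl)-4,5:7,8-di-O-isopropylidene-D-glycero-D-galacto-oct-1-enitol (triol)
Conditions: CH2=CHMgBr (5 equiv), THF, 0 °C → rt; aq. NH4Cl
Reagents that add atoms: none
Why: Grignard addition to the ring-opened hydroxy aldehyde of the lactol, in which magnesium chelation between the aldehyde oxygen and the adjacent dioxolane oxygen (Cram chelate model) should deliver vinyl to the exo face of the chelate and give the new C3 carbinol threo to O-4 (galacto), the configuration of target C4.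

**Step 3**
Reactants: 5 triol
Product: 6 4-C-{[(tert-butyldimethylsilyl)oxy]methyl}-1,2-dideoxy-4,5:7,8-di-O-isopropylidene-D-glycero-D-galacto-oct-1-enitol (3,6-diol)
Conditions: TBSCl (1.1 equiv), imidazole, CH2Cl2, 0 °C
Reagents that add atoms: tert-butyldimethylsilyl chloride, CC(C)(C)[Si](C)(C)Cl
Why: Selective silyl ether formation, the primary hydroxyl being silylated much faster than the two hindered secondary hydroxyls.

**Step 4**
Reactants: 6 3,6-diol; 7 benzoyl chloride (first equivalent)
Product: 8 3,6-di-O-benzoyl-4-C-{[(tert-butyldimethylsilyl)oxy]methyl}-1,2-dideoxy-4,5:7,8-di-O-isopropylidene-D-glycero-D-galacto-oct-1-enitol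
Conditions: BzCl (3 equiv), pyridine, DMAP (cat.), CH2Cl2, 0 °C → rt
Reagents that add atoms: benzoyl chloride (second equivalent), O=C(Cl)c1ccccc1
Why: DMAP-catalysed acylation (nucleophilic catalysis) of the two remaining secondary hydroxyls, each consuming one equivalent of benzoyl chloride, installs both benzoates of the target with retention at both carbinol carbons.

**Step 5**
Reactants: 8 dibenzoate
Product: 9 3,6-di-O-benzoyl-4-C-{[(tert-butyldimethylsilyl)oxy]methyl}-1,2-dideoxy-4,5-O-isopropylidene-D-glycero-D-galacto-oct-1-enitol (7,8-diol)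
Conditions: Zn(NO3)2·6H2O, MeCN, 50 °C
Reagents that add atoms: none
Why: Mild Lewis-acid-mediated acetal hydrolysis, in which the terminal monosubstituted dioxolane should open far faster than the fully substituted internal acetonide flanked by two benzoates, while silyl ether and esters are left alone.

**Step 6**
Reactants: 9 7,8-diol
Product: 11 3,6-di-O-benzoyl-4-C-{[(tert-butyldimethylsilyl)oxy]methyl}-1,2,7,8-tetradeoxy-4,5-O-isopropylidene-D-galacto-octa-1,7-dienitol, via 8-iodo-7-ol 10 (not isolated)
Conditions: PPh3, I2, imidazole, toluene, 90 °C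
Reagents that add atoms: none
Why: Garegg–Samuelsson deoxygenation of a vicinal diol, in which the primary hydroxyl is converted into the iodide, the secondary one into an alkoxyphosphonium, and iodide-induced anti elimination gives the terminal alkene without touching the neighbouring C6 stereocentre.

**Step 7**
Reactants: 11 diene
Product: 12 1,4-di-O-benzoyl-5-C-{[(tert-butyldimethylsilyl)oxy]methyl}-5,6-O-isopropylidene-cyclohex-2-ene-1,4,5,6-tetrol (target numbering; benzoates cis to each other and trans to the cis-fused dioxolane)
Conditions: second-generation Grubbs catalyst RuCl2(=CHPh)(H2IMes)(PCy3) (5 mol%), CH2Cl2 (0.005 M), 40 °C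
Reagents that add atoms: none
Why: Olefin metathesis by the Chauvin mechanism: the Ru=CHPh unit of the catalyst exchanges with one vinyl group, the resulting alkylidene undergoes intramolecular [2+2] cycloaddition with the second vinyl group, and the metallacyclobutane cycloreverts to the cyclohexene and a Ru=CH2 species, with ethene leaving irreversibly. The closest known reaction type is ring-closing metathesis of carbohydrate-derived 1,7-dienes with allylic oxygen substituents to conduritol-type cyclohexenes. The single ring formed is the six-membered carbocycle, closed by alkylidene transfer between the two terminal olefins of the 1,7-diene, and the ring size enforces the cis double bond. No stereocentre is formed or touched, so the four stereocentres of 11 are carried over unchanged. The selectivity needed is cyclisation over acyclic diene metathesis oligomerisation and over double-bond migration: the cis-fused dioxolane holds the two allylic carbons C3 and C6 of 11 syn so that the vinyl groups are within reach, high dilution suppresses oligomerisation, and with both allylic oxygens acylated no isomerisation to a ketone through a Ru–H species is open.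

**Step 8**
Reactants: 12 protected cyclohexene
Product: 13 (1R,4S,5S,6S)-5,6-dihydroxy-5-(hydroxymethyl)cyclohex-2-ene-1,4-diyl dibenzoate
Conditions: TFA/H2O (9:1), 0 °C → rt
Reagents that add atoms: none
Why: Aqueous acid hydrolyses the cis-fused acetonide and solvolyses the primary silyl ether in one operation, while the benzoates are inert to aqueous TFA and acyl migration to the freed hydroxyls, a base-promoted process, should stay slow; no stereocentre is involved.

**Compound list**
1 | 2,3:5,6-di-O-isopropylidene-α-D-mannofuranose (diacetone-D-mannose) | O[C@H]1O[C@H]([C@H]2COC(C)(C)O2)[C@@H]3OC(C)(C)O[C@H]13 | starting material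
2 | formaldehyde | C=O | starting material
3 | 2-C-(hydroxymethyl)-2,3:5,6-di-O-isopropylidene-D-mannofuranose (one anomer drawn) | O[C@H]1O[C@H]([C@H]2COC(C)(C)O2)[C@@H]3OC(C)(C)O[C@]13CO | intermediate
4 | vinylmagnesium bromide | C=C[Mg]Br | starting material
5 | 1,2-dideoxy-4-C-(hydroxymethyl)-4,5:7,8-di-O-isopropylidene-D-glycero-D-galacto-oct-1-enitol | C=C[C@H](O)[C@@]1(CO)OC(C)(C)O[C@H]1[C@H](O)[C@H]1COC(C)(C)O1 | intermediate
6 | 4-C-{[(tert-butyldimethylsilyl)oxy]methyl}-1,2-dideoxy-4,5:7,8-di-O-isopropylidene-D-glycero-D-galacto-oct-1-enitol | C=C[C@H](O)[C@@]1(CO[Si](C)(C)C(C)(C)C)OC(C)(C)O[C@H]1[C@H](O)[C@H]1COC(C)(C)O1 | intermediate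
7 | benzoyl chloride | O=C(Cl)c1ccccc1 | starting material
8 | 3,6-di-O-benzoyl-4-C-{[(tert-butyldimethylsilyl)oxy]methyl}-1,2-dideoxy-4,5:7,8-di-O-isopropylidene-D-glycero-D-galacto-oct-1-enitol | C=C[C@H](OC(=O)c2ccccc2)[C@@]1(CO[Si](C)(C)C(C)(C)C)OC(C)(C)O[C@H]1[C@H](OC(=O)c2ccccc2)[C@H]1COC(C)(C)O1 | intermediate
9 | 3,6-di-O-benzoyl-4-C-{[(tert-butyldimethylsilyl)oxy]methyl}-1,2-dideoxy-4,5-O-isopropylidene-D-glycero-D-galacto-oct-1-enitol (7,8-diol) | C=C[C@H](OC(=O)c2ccccc2)[C@@]1(CO[Si](C)(C)C(C)(C)C)OC(C)(C)O[C@H]1[C@H](OC(=O)c2ccccc2)[C@H](O)CO | intermediate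
10 | 8-deoxy-8-iodo derivative of 9 (8-iodo-7-ol, formed in situ in step 6) | C=C[C@H](OC(=O)c2ccccc2)[C@@]1(CO[Si](C)(C)C(C)(C)C)OC(C)(C)O[C@H]1[C@H](OC(=O)c2ccccc2)[C@H](O)CI | intermediate
11 | 3,6-di-O-benzoyl-4-C-{[(tert-butyldimethylsilyl)oxy]methyl}-1,2,7,8-tetradeoxy-4,5-O-isopropylidene-D-galacto-octa-1,7-dienitol | C=C[C@H](OC(=O)c2ccccc2)[C@@]1(CO[Si](C)(C)C(C)(C)C)OC(C)(C)O[C@H]1[C@H](OC(=O)c2ccccc2)C=C | intermediate
12 | 1,4-di-O-benzoyl-5-C-{[(tert-butyldimethylsilyl)oxy]methyl}-5,6-O-isopropylidene-cyclohex-2-ene-1,4,5,6-tetrol (same configuration as 13 at all four ring stereocentres) | O=C(O[C@H]1C=C[C@@H](OC(=O)c2ccccc2)[C@@H]2OC(C)(C)O[C@]12CO[Si](C)(C)C(C)(C)C)c1ccccc1 | intermediate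
13 | (1R,4S,5S,6S)-5,6-dihydroxy-5-(hydroxymethyl)cyclohex-2-ene-1,4-diyl dibenzoate | O=C(O[C@H]1C=C[C@@H](OC(=O)c2ccccc2)[C@H](O)[C@@]1(O)CO)c1ccccc1 | target

Total step count: 8. Longest linear sequence: 8 steps (1 → 13).

**Steps most likely to fail**

1. Step 2, poor or reversed facial selectivity in the vinyl addition. A chelate through the dioxolane oxygen and one through the magnesium alkoxide of the CH2O group can direct the nucleophile to opposite faces, so the outcome is not secure. The fallback reverses the order in which vinyl and hydrogen are put on this carbon; it sets out from 3 and comes back at 5. The lactol is oxidised (I2, K2CO3, t-BuOH, rt) to 2-C-(hydroxymethyl)-2,3:5,6-di-O-isopropylidene-D-mannono-1,4-lactone F1. CH2=CHMgBr (THF, −78 °C) adds once to give 1-C-vinyl-2-C-(hydroxymethyl)-2,3:5,6-di-O-isopropylidene-D-mannofuranose F2, a hemiketal. Luche reduction (NaBH4, CeCl3·7H2O, MeOH, −40 °C) of its ring-opened vinyl ketone form should then give 5, because hydride now takes the face that vinyl preferred and the carbinol configuration is opposite to that of the direct adduct.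

2. Step 6, participation or migration of the neighbouring C6 benzoate at the iodohydrin or alkoxyphosphonium stage under hot, imidazole-buffered conditions, which would divert material from the elimination. The fallback is a Corey–Winter olefination; it sets out from 9 and comes back at 11. 1,1'-Thiocarbonyldiimidazole (toluene, 80 °C) should give the 7,8-cyclic thionocarbonate of 9 F3. Heating with P(OMe)3 (110 °C) should then give 11 by syn elimination, under neutral conditions and without a charged leaving group next to the benzoate.

3. Step 5, incomplete discrimination between the acid-labile groups (loss of the silyl ether or of the internal acetonide, or stalled hydrolysis). The fallback excises the terminal carbon instead of deoxygenating the diol; it sets out from 8 and comes back at 11, bypassing 9 and 10. H5IO6 (dry EtOAc, rt) should cleave the terminal acetonide and the liberated glycol in one pot to the C7 aldehyde of 8 F4, the old C8 leaving as formaldehyde. Takai–Lombardo methylenation (Zn, CH2Br2, TiCl4, THF/CH2Cl2, 0 °C), which is non-basic and selective for aldehydes over benzoates, should then give 11.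

**Further compounds**
F1 | step 2 | 2-C-(hydroxymethyl)-2,3:5,6-di-O-isopropylidene-D-mannono-1,4-lactone | O=C1O[C@H]([C@H]2COC(C)(C)O2)[C@@H]3OC(C)(C)O[C@]13CO
F2 | step 2 | 1-C-vinyl-2-C-(hydroxymethyl)-2,3:5,6-di-O-isopropylidene-D-mannofuranose (hemiketal, one anomer drawn) | O[C@@]1(C=C)O[C@H]([C@H]2COC(C)(C)O2)[C@@H]3OC(C)(C)O[C@]13CO
F3 | step 6 | 7,8-cyclic thionocarbonate of 9 | C=C[C@H](OC(=O)c2ccccc2)[C@@]1(CO[Si](C)(C)C(C)(C)C)OC(C)(C)O[C@H]1[C@H](OC(=O)c2ccccc2)[C@H]1COC(=S)O1
F4 | step 5 | C7 aldehyde of 8 (terminal dioxolane replaced by a formyl group) | C=C[C@H](OC(=O)c2ccccc2)[C@@]1(CO[Si](C)(C)C(C)(C)C)OC(C)(C)O[C@H]1[C@H](OC(=O)c2ccccc2)C=O
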